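What is the easy case? Take a flask in which no free catalyst is lost and the rate of making left-handed product, at a fixed composition, is first order in free catalyst: the rate then follows the charge, so the order is 1 and a doubled charge gives a factor of 2.

in all of them: left-handed substrate 0.80 M; right-handed substrate 0.80 M; free catalyst 4.2 mM; impurity 0.59 mM

| flask | reagent | remark |
|---|---|---|
| Monday's | 0.88 M | the very flask that is asked about, followed so far |
| flask | 0.880 M |  |

- Monday's (time / min: left-handed product / %): 6.00: 14; 20.0: 30; 30.0: 35; 50.0: 39; 80.0: 43; 90.0: 43

(standard deviation of a reading: 1.5 percentage points)

- free catalyst is single-handed; left-handed substrate and right-handed substrate are mirror images of each other, charged as a racemate, each of them at the stated concentration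
- no earlier run changes the charge of free catalyst; that part of a forecast is a guess

* apparent order in free catalyst when 50% of the left-handed substrate and right-handed substrate together are converted (percent change of the rate of making left-handed product for one percent more free catalyst charged)
* factor on the rate of making left-handed product when 50% of the left-handed substrate and right-handed substrate together are converted if free catalyst is charged twice over

And this flask, with 0.59 mM of impurity beside 4.2 mM of free catalyst? I take the other end first. Suppose each impurity takes one free catalyst for good, which is catalyst poisoning. A charge barely above the impurity then leaves very little working, a small addition multiplies that little, and the order climbs steeply.

How do you join the two ends? With one line: the working catalyst is the charge minus the impurity, 3.61 mM in this flask, and the rate follows it. One percent more charge adds one percent of the charge to the working catalyst, so the apparent order is the charge divided by the working catalyst, 1.16.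

Where is that weak? Monday's run held the charge at 4.2 mM, so the capture of one for one and the first order in working catalyst are my assumptions, not readings. Its last reading of left-handed product, 43%, also lies below the 50% conversion asked about, so I must assume the capture is over by then.

Does more catalyst not change the composition at that conversion? If the rates of using both substrates go with the working catalyst to the same power, and the capture is over early, the path stays the same and a faster flask reaches the same composition sooner. The factor for a doubled charge is then the new working catalyst over the old, 2.16.

The forecast, assuming that “the impurity titrates catalyst”, gives 1.15 and 2.15.

The flask gives an order of 1.2 and a factor of 2.16.

    reagent + free catalyst + left-handed substrate → free catalyst + left-handed product (k = 23.2 L² mol⁻² min⁻¹)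
    reagent + free catalyst + right-handed substrate → free catalyst + right-handed product (k = 0.166 L² mol⁻² min⁻¹)
    free catalyst + impurity → spent catalyst (k = 7620 L mol⁻¹ min⁻¹)

In the flask this conversion is reached at 4.14 h, while impurity already stands at 0% after 0.800 h. One over the carried ratio is 86.2%, the working share of the charge, and after 4.00 h free catalyst stands at 86.0% of the catalyst charged, with spent catalyst at 14.0%.

The readings are calculated with constants of no real substance; the scatter is artificial.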